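**Plan**
Hydroazulene numbering: C1 (carbinol, i-Pr), C3a (quaternary, Me), C4 (C=O), C5=C6 (Me), C7, C8 (O-ester), C8a.
Retrosynthesis cuts, in order: the ester C8–O; the C8 carbinol (back to a C8 ketone); the C5=C6 unsaturation (back to a C4 silyl enol ether); then both ring bonds C3a–C8a and C6–C7 at once in a (4+3) cycloaddition.
Enabling feature: C7–C8(O)–C8a of the seven-membered ring is an oxyallyl unit, C3a–C4(O)–C5=C6 is the footprint of a 2-silyloxy-1,3-diene, and the C1 oxygen next to C8a can be an oxirane oxygen whose opening creates the cation.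
Forward: the acyclic C15 chain is joined by B-alkyl Suzuki coupling (C1–C2) and propenyl addition; the five- and seven-membered rings arise together in step 10; then enone, C8 carbinol and ester follow.
Stereochemistry: C1 from a carbinol-directed epoxidation (carbinol from asymmetric transfer hydrogenation); C8a and C3a relayed from C1 in the cycloaddition; C8 by reduction directed by the C1 hydroxyl.

Key step: step 10

Assumption: the methyl-bearing carbon brought in with 8 is racemic; it becomes sp2 in 18, so 12 and 15–17 are carried as epimer mixtures at that carbon (left unspecified in their SMILES).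

**Step 1**
Reactants: 1 3-methylbut-1-yne; 2 N-methoxy-N-methylacetamide
Product: 4 5-methylhex-3-yn-2-one, via lithium 3-methylbut-1-yn-1-ide 3 (not isolated)
Conditions: n-BuLi, THF, −78 °C; then 2, −78 → 0 °C; aq NH4Cl
Reagents that add atoms: none
Why: Acylation of a lithium acetylide by a Weinreb amide stops at the ketone because the chelated tetrahedral adduct survives until work-up (Weinreb ketone synthesis).

**Step 2**
Reactants: 4 5-methylhex-3-yn-2-one
Product: 5 (2S)-5-methylhex-3-yn-2-ol
Conditions: RuCl[(S,S)-TsDPEN](p-cymene) (cat.), i-PrOH, rt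
Reagents that add atoms: none
Why: Noyori asymmetric transfer hydrogenation differentiates the alkynyl and methyl groups of alkynyl ketones; the (S,S)-catalyst is expected to give the (S)-carbinol, the source of all later stereocentres.

**Step 3**
Reactants: 5 (2S)-5-methylhex-3-yn-2-ol
Product: 7 (2S,3Z)-4-iodo-5-methylhex-3-en-2-ol, via cyclic alkenylaluminate 6 (not isolated)
Conditions: Red-Al, THF, 0 °C → rt; then I2, THF, −78 °C
Reagents that add atoms: iodine, II
Why: Alkoxide-directed trans-hydroalumination places aluminium on the distal alkyne carbon in a five-membered chelate, and iodinolysis with retention gives the (Z)-γ-iodo allylic alcohol, which fixes the trisubstituted alkene geometry.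

**Step 4**
Reactants: 8 2-methylbut-3-enoic acid (racemic); 9 N,O-dimethylhydroxylamine hydrochloride
Product: 10 N-methoxy-N,2-dimethylbut-3-enamide (racemic)
Conditions: EDC·HCl, N-methylmorpholine, CH2Cl2, 0 °C
Reagents that add atoms: none
Why: Carbodiimide amide coupling; the weak base and low temperature should keep the β,γ-double bond out of conjugation.

**Step 5**
Reactants: 10 N-methoxy-N,2-dimethylbut-3-enamide; 7 (2S,3Z)-4-iodo-5-methylhex-3-en-2-ol
Product: 12 (5E,7S)-7-hydroxy-N-methoxy-N,2-dimethyl-5-(propan-2-yl)oct-5-enamide (2-epimers), via B-alkyl-9-BBN adduct 11 (not isolated)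
Conditions: 9-BBN, THF, 0 °C → rt; then 7, Pd(dppf)Cl2, AsPh3, Cs2CO3, DMF/H2O, rt
Reagents that add atoms: none
Why: B-alkyl Suzuki–Miyaura coupling: anti-Markovnikov hydroboration of the terminal alkene, then sp3–sp2 coupling with retention of the iodide geometry, forms C1–C2 and tolerates the free hydroxyl and the Weinreb amide.

**Step 6**
Reactants: 12 (5E,7S)-7-hydroxy-N-methoxy-N,2-dimethyl-5-(propan-2-yl)oct-5-enamide; 13 (E)-1-bromoprop-1-ene
Product: 15 (2E,8E,10S)-10-hydroxy-5-methyl-8-(propan-2-yl)undeca-2,8-dien-4-one (5-epimers), via (E)-prop-1-enyllithium 14 (not isolated)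
Conditions: 13, t-BuLi, Et2O, −78 °C; then 12 (THF), −78 → 0 °C (excess 14); cold aq NH4Cl
Reagents that add atoms: none
Why: Halogen–lithium exchange with retention gives the (E)-alkenyllithium; after the first equivalent deprotonates the hydroxyl, addition to the Weinreb amide stops at the chelated adduct and releases the (E)-enone on work-up (Weinreb ketone synthesis).

**Step 7**
Reactants: 15 (2E,8E,10S)-10-hydroxy-5-methyl-8-(propan-2-yl)undeca-2,8-dien-4-one
Product: 16 (2E)-7-[(2R,3R)-3-[(1S)-1-hydroxyethyl]-2-(propan-2-yl)oxiran-2-yl]-5-methylhept-2-en-4-one (5-epimers)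
Conditions: mCPBA, NaHCO3, CH2Cl2, 0 °C
Reagents that add atoms: 3-chloroperbenzoic acid, OOC(=O)c1cccc(Cl)c1
Why: Hydroxyl-directed peracid epoxidation: A(1,3) strain from the cis alkyl chain holds the carbinol hydrogen in the alkene plane, so oxygen is delivered syn to the hydroxyl to give the threo epoxy alcohol and hence the (R) configuration of the future C1; the electron-poor enone alkene should not react.

**Step 8**
Reactants: 16 threo epoxy alcohol
Product: 17 (2E)-7-[(2R,3S)-3-acetyl-2-(propan-2-yl)oxiran-2-yl]-5-methylhept-2-en-4-one (5-epimers)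
Conditions: Dess–Martin periodinane, NaHCO3, CH2Cl2, 0 °C → rt
Reagents that add atoms: none
Why: Dess–Martin oxidation under buffered conditions turns the carbinol, whose directing role is finished, into the methyl ketone without opening the oxirane.

**Step 9**
Reactants: 17 epoxy diketone
Product: 18 (2R,3S)-2-[(5E)-3-methyl-4-(triethylsilyloxy)hepta-3,5-dien-1-yl]-2-(propan-2-yl)-3-[1-(triethylsilyloxy)ethenyl]oxirane (3E/3Z mixture)
Conditions: LDA (2.4 equiv), Et3SiCl (internal quench), THF, −78 °C; Et3N, pentane, filtration; used crude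
Reagents that add atoms: chlorotriethylsilane, CC[Si](Cl)(CC)CC
Why: Kinetic deprotonation with in situ O-silylation: the epoxy ketone can enolise only towards its methyl group and the enone is deprotonated at the α'-methine to the cross-conjugated dienolate, so both enol silanes form in one operation (the geometry of the tetrasubstituted enol ether is not controlled).

**Step 10**
Reactants: 18 epoxy bis(enol silane)
Product: 19 (1R,3aS,8aR)-3a,6-dimethyl-1-(propan-2-yl)-1,4-bis(triethylsilyloxy)-2,3,3a,6,7,8a-hexahydroazulen-8(1H)-one (6-epimers)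
Conditions: Et3SiOTf (10–20 mol %), CH2Cl2 (0.005–0.01 M), −78 °C; Et3N quench
Reagents that add atoms: none
Why: Proposed new method: Et3Si+ should silylate the oxirane oxygen and ionise the C8a–O bond, which is allylic to the enol silane, to a 2-(triethylsilyloxy)allyl cation over C7–C8–C8a; its C8a end is attacked by the nucleophilic C3a end of the tethered 2-silyloxydiene and the enol silane carbon C7 then closes onto C6 of the resulting silylated enone, with release of Et3Si+ (stepwise or asynchronous (4+3) cycloaddition). The closest known reaction type is the silyl-triflate-catalysed (4+3) cycloaddition of epoxy enol silanes with dienes, together with intramolecular oxyallyl (4+3) cycloadditions through three-atom tethers that give hydroazulenones; new here is that the tether runs through the distal oxirane carbon, so that the epoxide oxygen remains as the C1 silyl ether inside the new five-membered ring, and that the 4π partner is a 2-silyloxydiene. Ring closures: the cyclopentane closes by C3a–C8a bond formation, exo with respect to the enol ether double bond and endo with respect to the oxirane, so a backside displacement is impossible and a free cation (SN1) is required; the cycloheptane closes by C6–C7 bond formation, 7-endo onto the silylated enone, as the second bond of the (4+3) process. Stereocentres: C1 is untouched because its C–O bond is kept; C8a is controlled by C1, since with the tether perpendicular to the cation plane allylic strain places the isopropyl group beside H-8a and the silyloxy group beside C8, so that C8 ends cis to the C1 oxygen; C3a is controlled relative to C8a by an extended (exo-type) arrangement of enol ether and cation that should give the trans ring fusion with the methyl anti to H-8a, for either enol ether geometry because C3a reacts as a planar carbon; C6 forms as a mixture and is removed in step 11. The step needs ionisation of the secondary allylic rather than the tertiary C–O bond (secured by overlap of that bond with the electron-rich enol ether and by catalytic Lewis acid at −78 °C), (4+3) rather than (3+2) closure (1,4-attack on the silylated enone avoids two adjacent fully substituted carbons) and trans rather than cis fusion (the compact alternative would stack the diene over the oxyallyl unit on the face that carries the C1 triethylsilyloxy group), while high dilution suppresses intermolecular reaction.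

**Step 11**
Reactants: 19 cycloadduct
Product: 21 (1R,3aS,8aR)-1-hydroxy-3a,6-dimethyl-1-(propan-2-yl)-2,3,3a,8a-tetrahydroazulene-4,8(1H,7H)-dione, via enedione triethylsilyl ether 20 (not isolated)
Conditions: Pd(OAc)2 (1.1 equiv), MeCN, rt; then aq HF, MeCN, 0 °C
Reagents that add atoms: none
Why: Saegusa–Ito oxidation: the palladium enolate formed regiospecifically from the enol silane can undergo β-hydride elimination only towards C6 (C3a is quaternary), which installs the C5=C6 enone and removes the C6 stereocentre; fluoride then cleaves the tertiary silyl ether under non-basic conditions that avoid retro-aldol cleavage.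

**Step 12**
Reactants: 21 hydroxy enedione
Product: 22 (1R,3aS,8S,8aS)-1,8-dihydroxy-3a,6-dimethyl-1-(propan-2-yl)-2,3,3a,7,8,8a-hexahydroazulen-4(1H)-one
Conditions: Me4NBH(OAc)3, MeCN/AcOH, −30 → −20 °C
Reagents that add atoms: none
Why: Evans–Saksena reduction: the C1 hydroxyl, cis to C8 on the five-membered ring, exchanges onto boron and delivers hydride to the top face of the C8 ketone (1,3-anti diol, C8 S), while the unligated enone is not reduced by the triacetoxyborohydride.

**Step 13**
Reactants: 22 diol; 23 3,4-dimethoxybenzoyl chloride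
Product: 24 (1R,3aS,8S,8aS)-1-hydroxy-3a,6-dimethyl-4-oxo-1-(propan-2-yl)-1,2,3,3a,4,7,8,8a-octahydroazulen-8-yl 3,4-dimethoxybenzoate
Conditions: Et3N, DMAP, CH2Cl2, 0 °C → rt
Reagents that add atoms: none
Why: DMAP-catalysed acylation is selective for the secondary C8 hydroxyl over the tertiary C1 hydroxyl.

**Compound list**
1 | 3-methylbut-1-yne | CC(C)C#C | starting material
2 | N-methoxy-N-methylacetamide | CC(=O)N(C)OC | starting material
3 | lithium 3-methylbut-1-yn-1-ide | [Li]C#CC(C)C | intermediate
4 | 5-methylhex-3-yn-2-one | CC(=O)C#CC(C)C | intermediate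
5 | (2S)-5-methylhex-3-yn-2-ol | C[C@H](O)C#CC(C)C | intermediate
6 | sodium (5S)-2,2-bis(2-methoxyethoxy)-5-methyl-3-(propan-2-yl)-2,5-dihydro-1,2-oxaaluminol-2-uide (cyclic alkenylaluminate) | [Na+].C[C@@H]1O[Al-](OCCOC)(OCCOC)C(C(C)C)=C1 | intermediate
7 | (2S,3Z)-4-iodo-5-methylhex-3-en-2-ol | C[C@H](O)/C=C(\I)C(C)C | intermediate
8 | 2-methylbut-3-enoic acid (racemic) | C=CC(C)C(O)=O | starting material
9 | N,O-dimethylhydroxylamine hydrochloride | CNOC.Cl | starting material
10 | N-methoxy-N,2-dimethylbut-3-enamide (racemic) | C=CC(C)C(=O)N(C)OC | intermediate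
11 | 4-(9-borabicyclo[3.3.1]nonan-9-yl)-N-methoxy-N,2-dimethylbutanamide | CON(C)C(=O)C(C)CCB1C2CCCC1CCC2 | intermediate
12 | (5E,7S)-7-hydroxy-N-methoxy-N,2-dimethyl-5-(propan-2-yl)oct-5-enamide (2-epimers) | C[C@H](O)/C=C(\CCC(C)C(=O)N(C)OC)C(C)C | intermediate
13 | (E)-1-bromoprop-1-ene | C/C=C/Br | starting material
14 | (E)-prop-1-enyllithium | C/C=C/[Li] | intermediate
15 | (2E,8E,10S)-10-hydroxy-5-methyl-8-(propan-2-yl)undeca-2,8-dien-4-one (5-epimers) | C[C@H](O)/C=C(\CCC(C)C(=O)/C=C/C)C(C)C | intermediate
16 | (2E)-7-[(2R,3R)-3-[(1S)-1-hydroxyethyl]-2-(propan-2-yl)oxiran-2-yl]-5-methylhept-2-en-4-one (5-epimers) | C[C@H](O)[C@H]1O[C@@]1(C(C)C)CCC(C)C(=O)/C=C/C | intermediate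
17 | (2E)-7-[(2R,3S)-3-acetyl-2-(propan-2-yl)oxiran-2-yl]-5-methylhept-2-en-4-one (5-epimers) | CC(=O)[C@H]1O[C@@]1(C(C)C)CCC(C)C(=O)/C=C/C | intermediate
18 | (2R,3S)-2-[(5E)-3-methyl-4-(triethylsilyloxy)hepta-3,5-dien-1-yl]-2-(propan-2-yl)-3-[1-(triethylsilyloxy)ethenyl]oxirane (3E/3Z mixture) | C=C(O[Si](CC)(CC)CC)[C@H]1O[C@@]1(C(C)C)CCC(C)=C(O[Si](CC)(CC)CC)/C=C/C | intermediate
19 | (1R,3aS,8aR)-3a,6-dimethyl-1-(propan-2-yl)-1,4-bis(triethylsilyloxy)-2,3,3a,6,7,8a-hexahydroazulen-8(1H)-one (6-epimers; trans-fused) | O=C1CC(C)C=C(O[Si](CC)(CC)CC)[C@@]2(C)CC[C@@](O[Si](CC)(CC)CC)(C(C)C)[C@H]12 | intermediate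
20 | (1R,3aS,8aR)-3a,6-dimethyl-1-(propan-2-yl)-1-(triethylsilyloxy)-2,3,3a,8a-tetrahydroazulene-4,8(1H,7H)-dione | O=C1CC(C)=CC(=O)[C@@]2(C)CC[C@@](O[Si](CC)(CC)CC)(C(C)C)[C@H]12 | intermediate
21 | (1R,3aS,8aR)-1-hydroxy-3a,6-dimethyl-1-(propan-2-yl)-2,3,3a,8a-tetrahydroazulene-4,8(1H,7H)-dione | O=C1CC(C)=CC(=O)[C@@]2(C)CC[C@@](O)(C(C)C)[C@H]12 | intermediate
22 | (1R,3aS,8S,8aS)-1,8-dihydroxy-3a,6-dimethyl-1-(propan-2-yl)-2,3,3a,7,8,8a-hexahydroazulen-4(1H)-one | O[C@H]1CC(C)=CC(=O)[C@@]2(C)CC[C@@](O)(C(C)C)[C@H]12 | intermediate
23 | 3,4-dimethoxybenzoyl chloride | COc1ccc(C(Cl)=O)cc1OC | starting material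
24 | (1R,3aS,8S,8aS)-1-hydroxy-3a,6-dimethyl-4-oxo-1-(propan-2-yl)-1,2,3,3a,4,7,8,8a-octahydroazulen-8-yl 3,4-dimethoxybenzoate | COc1ccc(C(=O)O[C@H]2CC(C)=CC(=O)[C@@]3(C)CC[C@@](O)(C(C)C)[C@H]23)cc1OC | target

**Step count**
Total: 13 steps. Longest linear sequence: 12 steps (steps 1–3 and 5–13, from 3-methylbut-1-yne).

**Steps most likely to fail**

1. Step 10 (Proposed new method). What may go wrong: ionisation of the tertiary C1–O bond of the silylated oxirane, followed by hydride or alkyl shift (a Meinwald- or semipinacol-type rearrangement), instead of formation of the silyloxyallyl cation. The fallback uses known chemistry and a leaving group that can depart only from C8a. It sets out from 17. Lithium bromide in acetic acid/THF opens the α,β-epoxy ketone by SN2 attack at the carbonyl-activated carbon, as halides are known to do with such epoxides, and silylation of the tertiary hydroxyl (Me3SiOTf, 2,6-lutidine) gives (2E)-9-bromo-5-methyl-8-(propan-2-yl)-8-(trimethylsilyloxy)undec-2-ene-4,10-dione F1. Kinetic double enolisation as in step 9 (LDA, Et3SiCl) gives the 2-silyloxyallyl bromide bis(enol silane) F2. Silver triflate with a hindered pyridine in CH2Cl2 at −78 °C abstracts bromide, and the 2-silyloxyallyl cation cycloadds to the tethered silyloxydiene, as in the known silver-promoted (4+3) cycloadditions of 2-silyloxyallyl halides. This gives the 1-trimethylsilyl ether analogue of the cycloadduct F3, which under the conditions of step 11 comes back to the route at 21.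

2. Step 12. What may go wrong: slow exchange of the hindered tertiary hydroxyl onto boron, so that no intramolecular hydride delivery takes place and the ketone is either left or reduced from the open bottom face. The fallback sets out from 21. Sodium borohydride in CH2Cl2/MeOH at −78 °C reduces the saturated ketone in the presence of the enone and, attacking anti to the C1 oxygen and the angular methyl, should give mainly the C8 epimer, (1R,3aS,8R,8aS)-1,8-dihydroxy-3a,6-dimethyl-1-(propan-2-yl)-2,3,3a,7,8,8a-hexahydroazulen-4(1H)-one F4. Mitsunobu esterification of F4 with 3,4-dimethoxybenzoic acid (PPh3, DIAD, toluene) inverts C8 and comes back to the route at 24.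

3. Step 11. What may go wrong: slow β-hydride elimination from the hindered palladium enolate beside the quaternary C3a, with protodesilylation to the saturated diketone, which can no longer be dehydrogenated regioselectively. The fallback sets out from 19. Phenylselenenyl chloride (CH2Cl2, −78 °C) reacts with the enol silane to give the α-selenide, (1R,3aS,8aR)-3a,6-dimethyl-5-(phenylselanyl)-1-(propan-2-yl)-1-(triethylsilyloxy)hexahydroazulene-4,8-dione F5. Oxidation (H2O2, pyridine, 0 °C) and selenoxide syn-elimination, possible only towards C6, comes back to the route at 20, which is desilylated as in step 11.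

**Further compounds**
F1 | step 10 | (2E)-9-bromo-5-methyl-8-(propan-2-yl)-8-(trimethylsilyloxy)undec-2-ene-4,10-dione | CC(=O)[C@H](Br)[C@](O[Si](C)(C)C)(C(C)C)CCC(C)C(=O)/C=C/C
F2 | step 10 | bis(triethylsilyl) enol ether of F1 (2-silyloxyallyl bromide) | C=C(O[Si](CC)(CC)CC)[C@H](Br)[C@](O[Si](C)(C)C)(C(C)C)CCC(C)=C(O[Si](CC)(CC)CC)/C=C/C
F3 | step 10 | (1R,3aS,8aR)-3a,6-dimethyl-1-(propan-2-yl)-4-(triethylsilyloxy)-1-(trimethylsilyloxy)-2,3,3a,6,7,8a-hexahydroazulen-8(1H)-one | O=C1CC(C)C=C(O[Si](CC)(CC)CC)[C@@]2(C)CC[C@@](O[Si](C)(C)C)(C(C)C)[C@H]12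
F4 | step 12 | (1R,3aS,8R,8aS)-1,8-dihydroxy-3a,6-dimethyl-1-(propan-2-yl)-2,3,3a,7,8,8a-hexahydroazulen-4(1H)-one | O[C@@H]1CC(C)=CC(=O)[C@@]2(C)CC[C@@](O)(C(C)C)[C@H]12
F5 | step 11 | (1R,3aS,8aR)-3a,6-dimethyl-5-(phenylselanyl)-1-(propan-2-yl)-1-(triethylsilyloxy)hexahydroazulene-4,8-dione | O=C1CC(C)C([Se]c2ccccc2)C(=O)[C@@]3(C)CC[C@@](O[Si](CC)(CC)CC)(C(C)C)[C@H]13
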